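Ring C is fused to ring A through the adjacent carbons C4a and C8a, and its O1–C2–C3–C4 chain is an enal in disguise. Everything rests on cutting C4–C4a and O1–C8a: a 3-methoxyaryne spanning C4a/C8a, steered by the C5 methoxy group and already bearing the C8 prenyl group and a protected C7 oxygen, is trapped by a 4-oxygenated cinnamaldehyde. Polar [2+2] addition of the carbonyl makes both aryl bonds at once; the benzoxete opens to an o-quinone methide whose oxa-6π closure transfers the oxygen from C4 to C2, giving the flav-3-ene. Copper-catalysed enantioselective hydroboration (a kinetic resolution) then sets the 2,3-trans carbinol, and acetal cleavage finishes.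

Key step: step 9

Assumption: (R,R)-Ph-BPE is taken to be the ligand enantiomer whose copper complex consumes the (2S)-enantiomer of the racemic chromene in step 10; if the sense is opposite, (S,S)-Ph-BPE is used instead. MOM = methoxymethyl; flavan numbering (O1, C2, C3, C4, C4a, C5–C8, C8a) is used for all ring positions.

Step 1
Reactants: 1 5-methoxybenzene-1,3-diol
Product: 2 1-methoxy-3,5-bis(methoxymethoxy)benzene
Conditions: MOMCl (2.5 equiv), iPr2NEt, CH2Cl2, 0 °C to rt
Reagents that add atoms: chloromethyl methyl ether, COCCl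
Why: O-alkylation of both phenols with the chloromethyl ether under amine base (Williamson-type etherification) gives the symmetric bis-acetal, which carries the two directing groups needed in step 2.

Step 2
Reactants: 2 1-methoxy-3,5-bis(methoxymethoxy)benzene
Product: 4 5-methoxy-1,3-bis(methoxymethoxy)-2-(3-methylbut-2-en-1-yl)benzene, via aryllithium 3 (not isolated)
Conditions: n-BuLi, THF, 0 °C to rt; CuBr·SMe2 (10 mol %), prenyl bromide, −78 °C to rt
Reagents that add atoms: 1-bromo-3-methylbut-2-ene (prenyl bromide), CC(C)=CCBr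
Why: Directed ortho-metalation takes place at the carbon flanked by the two chelating MOM acetals (the future C8), and copper-catalysed allylic substitution of the aryllithium at the primary carbon of prenyl bromide should give the linear prenyl arene.

Step 3
Reactants: 4 5-methoxy-1,3-bis(methoxymethoxy)-2-(3-methylbut-2-en-1-yl)benzene
Product: 5 2-bromo-1-methoxy-3,5-bis(methoxymethoxy)-4-(3-methylbut-2-en-1-yl)benzene
Conditions: NBS (1.0 equiv), MeCN, −20 to 0 °C, dark
Reagents that add atoms: N-bromosuccinimide, O=C1CCC(=O)N1Br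
Why: Electrophilic aromatic bromination of the 1,3,5-trioxygenated ring should outrun attack on the prenyl alkene, and the two remaining ring positions are equivalent by symmetry, so only one monobromide (bromine at the future C4a) can form.

Step 4
Reactants: 5 2-bromo-1-methoxy-3,5-bis(methoxymethoxy)-4-(3-methylbut-2-en-1-yl)benzene
Product: 6 4-bromo-5-methoxy-2-(3-methylbut-2-en-1-yl)benzene-1,3-diol
Conditions: conc. HCl (cat.), MeOH, rt
Reagents that add atoms: none
Why: Acid-catalysed transacetalization of the two aryl MOM acetals to methanol frees the resorcinol, and the mild conditions should keep the prenyl group from cyclizing onto the ortho hydroxyls.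

Step 5
Reactants: 6 4-bromo-5-methoxy-2-(3-methylbut-2-en-1-yl)benzene-1,3-diol
Product: 10 3-hydroxy-5-methoxy-2-(3-methylbut-2-en-1-yl)-6-(trimethylsilyl)phenyl trifluoromethanesulfonate, via bis(trimethylsilyl) ether 7 (not isolated), via lithium phenolate 8 (not isolated), via silyl ether triflate 9 (not isolated)
Conditions: HMDS, THF, 70 °C, then evaporation; n-BuLi, THF, −100 to −78 °C; Tf2O, −100 to −78 °C; aq NH4Cl; MeOH, citric acid (cat.), rt
Reagents that add atoms: hexamethyldisilazane, C[Si](C)(C)N[Si](C)(C)C; trifluoromethanesulfonic anhydride, O=S(=O)(OS(=O)(=O)C(F)(F)F)C(F)(F)F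
Why: O-silylation, bromine–lithium exchange and 1,3 O→C silyl migration (retro-Brook rearrangement) move silicon only from the oxygen next to bromine, so that phenolate alone is triflated, which differentiates the two formerly equivalent oxygens before methanolysis frees the remote phenol.

Step 6
Reactants: 10 3-hydroxy-5-methoxy-2-(3-methylbut-2-en-1-yl)-6-(trimethylsilyl)phenyl trifluoromethanesulfonate
Product: 11 5-methoxy-3-(methoxymethoxy)-2-(3-methylbut-2-en-1-yl)-6-(trimethylsilyl)phenyl trifluoromethanesulfonate
Conditions: MOMCl, iPr2NEt, CH2Cl2, 0 °C to rt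
Reagents that add atoms: chloromethyl methyl ether, COCCl
Why: O-alkylation of the remaining phenol under amine base protects the future C7 oxygen, and the aryl silane and the triflate should be inert to these fluoride-free conditions.

Step 7
Reactants: 12 4-hydroxybenzaldehyde
Product: 13 4-(methoxymethoxy)benzaldehyde
Conditions: MOMCl, iPr2NEt, CH2Cl2, 0 °C to rt
Reagents that add atoms: chloromethyl methyl ether, COCCl
Why: O-alkylation of the phenol with the chloromethyl ether under amine base gives the acetal-protected aldehyde.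

Step 8
Reactants: 13 4-(methoxymethoxy)benzaldehyde
Product: 14 (2E)-3-[4-(methoxymethoxy)phenyl]prop-2-enal
Conditions: Ph3P=CHCHO (1.1 equiv), toluene, 80 °C
Reagents that add atoms: (triphenylphosphoranylidene)acetaldehyde, O=CC=P(c1ccccc1)(c1ccccc1)c1ccccc1
Why: Wittig olefination with the stabilized formyl ylide should give the E-enal, and the limited excess of ylide restrains a second homologation.

Step 9
Reactants: 11 5-methoxy-3-(methoxymethoxy)-2-(3-methylbut-2-en-1-yl)-6-(trimethylsilyl)phenyl trifluoromethanesulfonate; 14 (2E)-3-[4-(methoxymethoxy)phenyl]prop-2-enal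
Product: 18 (±)-5-methoxy-7-(methoxymethoxy)-2-[4-(methoxymethoxy)phenyl]-8-(3-methylbut-2-en-1-yl)-2H-chromene, via aryne 15 (not isolated), via benzoxete 16 (not isolated), via o-quinone methide 17 (not isolated)
Conditions: CsF (3 equiv), MeCN, rt, slow addition of 11 to 14 (2.5 equiv)
Reagents that add atoms: none
Why: Fluoride attacks silicon of 11 and expels triflate to give aryne 15; the carbonyl oxygen of 14 adds to C8a and the aryl anion developing at C4a collapses onto the carbonyl carbon, so that C4–C4a and O–C8a form in one polar, asynchronous [2+2] event that closes the four-membered benzoxete 16 (formally a 4-endo-trig collapse of the zwitterion). Thermal 4π ring opening of 16 gives the o-quinone methide 17, and a disrotatory oxa-6π electrocyclization of its Z-dienone closes pyran ring C by making O1–C2, which moves the oxygen from C4 to C2. The closest known reaction type is the fluoride-triggered reaction of 2-(trimethylsilyl)aryl triflates with α,β-unsaturated aldehydes to give 2H-chromenes, and for the regiochemistry the insertion of 3-methoxyarynes into formamide C=O bonds. The step needs regioselective capture of the unsymmetrical aryne: the inductively withdrawing C5 methoxy group distorts the triple bond so that the nucleophilic oxygen attacks the distal carbon C8a and the carbon–carbon bond forms at C4a beside it, while the C8 prenyl group is only a weak alkyl perturbation whose trisubstituted alkene cannot reach the aryne for an ene or [2+2] reaction. The Z geometry of 17 needed for closure is the one that keeps the styryl arm away from the C5 methoxy group, and excess 14 with slow release of the aryne should suppress capture of 17 by a second aryne. C2 is created without any control element, so 18 is racemic and the centre is resolved in step 10.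

Step 10
Reactants: 18 (±)-5-methoxy-7-(methoxymethoxy)-2-[4-(methoxymethoxy)phenyl]-8-(3-methylbut-2-en-1-yl)-2H-chromene
Product: 20 (2R,3S)-5-methoxy-7-(methoxymethoxy)-2-[4-(methoxymethoxy)phenyl]-8-(3-methylbut-2-en-1-yl)chroman-3-ol, via pinacol boronate 19 (not isolated)
Conditions: CuCl (5 mol %), (R,R)-Ph-BPE (6 mol %), NaOtBu (10 mol %), B2pin2 (0.55 equiv), MeOH (2 equiv), THF, 0 °C to rt; then 30 % H2O2, 2 M NaOH, 0 °C
Reagents that add atoms: bis(pinacolato)diboron, CC1(C)OB(OC1(C)C)B1OC(C)(C)C(C)(C)O1 (boron carried in 19 only); hydrogen peroxide, OO (the C3 oxygen of 20)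
Why: In this enantioselective copper-catalysed hydroboration run as a kinetic resolution, the ligated copper boryl adds syn across the styrenyl C3=C4 bond with boron at C3 and copper at benzylic C4 on the face anti to the C2 aryl group, methanol protonates the C–Cu bond, the chiral bisphosphine lets only the (2S)-enantiomer of 18 react while the (2R)-enantiomer is left behind, and oxidation of the C–B bond with retention gives the 2,3-trans alcohol (the C2 descriptor changes from S to R only through the CIP priorities), the unactivated prenyl alkene being inert to borylcupration.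

Step 11
Reactants: 20 (2R,3S)-5-methoxy-7-(methoxymethoxy)-2-[4-(methoxymethoxy)phenyl]-8-(3-methylbut-2-en-1-yl)chroman-3-ol
Product: 21 8-prenylafzelechin 5-methyl ether, (2R,3S)-2-(4-hydroxyphenyl)-5-methoxy-8-(3-methylbut-2-en-1-yl)chromane-3,7-diol
Conditions: HCl (cat.), MeOH, 0 °C to rt
Reagents that add atoms: none
Why: Acid-catalysed methanolysis of the two aryl MOM acetals under mild conditions should free both phenols without ionizing the C2–O1 bond or cyclizing the prenyl group, and no stereocentre is touched.

Compound list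
1 | 5-methoxybenzene-1,3-diol (5-methoxyresorcinol) | COc1cc(O)cc(O)c1 | starting material
2 | 1-methoxy-3,5-bis(methoxymethoxy)benzene | COCOc1cc(OC)cc(OCOC)c1 | intermediate
3 | [4-methoxy-2,6-bis(methoxymethoxy)phenyl]lithium | [Li]c1c(OCOC)cc(OC)cc1OCOC | intermediate (not isolated)
4 | 5-methoxy-1,3-bis(methoxymethoxy)-2-(3-methylbut-2-en-1-yl)benzene | COCOc1cc(OC)cc(OCOC)c1CC=C(C)C | intermediate
5 | 2-bromo-1-methoxy-3,5-bis(methoxymethoxy)-4-(3-methylbut-2-en-1-yl)benzene | COc1cc(OCOC)c(CC=C(C)C)c(OCOC)c1Br | intermediate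
6 | 4-bromo-5-methoxy-2-(3-methylbut-2-en-1-yl)benzene-1,3-diol | COc1cc(O)c(CC=C(C)C)c(O)c1Br | intermediate
7 | 4-bromo-5-methoxy-2-(3-methylbut-2-en-1-yl)-1,3-bis(trimethylsilyloxy)benzene | COc1cc(O[Si](C)(C)C)c(CC=C(C)C)c(O[Si](C)(C)C)c1Br | intermediate (not isolated)
8 | lithium 3-methoxy-6-(3-methylbut-2-en-1-yl)-2-(trimethylsilyl)-5-(trimethylsilyloxy)phenolate | COc1cc(O[Si](C)(C)C)c(CC=C(C)C)c([O-])c1[Si](C)(C)C.[Li+] | intermediate (not isolated)
9 | 5-methoxy-2-(3-methylbut-2-en-1-yl)-6-(trimethylsilyl)-3-(trimethylsilyloxy)phenyl trifluoromethanesulfonate | COc1cc(O[Si](C)(C)C)c(CC=C(C)C)c(OS(=O)(=O)C(F)(F)F)c1[Si](C)(C)C | intermediate (not isolated)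
10 | 3-hydroxy-5-methoxy-2-(3-methylbut-2-en-1-yl)-6-(trimethylsilyl)phenyl trifluoromethanesulfonate | COc1cc(O)c(CC=C(C)C)c(OS(=O)(=O)C(F)(F)F)c1[Si](C)(C)C | intermediate
11 | 5-methoxy-3-(methoxymethoxy)-2-(3-methylbut-2-en-1-yl)-6-(trimethylsilyl)phenyl trifluoromethanesulfonate | COCOc1cc(OC)c([Si](C)(C)C)c(OS(=O)(=O)C(F)(F)F)c1CC=C(C)C | intermediate
12 | 4-hydroxybenzaldehyde | O=Cc1ccc(O)cc1 | starting material
13 | 4-(methoxymethoxy)benzaldehyde | COCOc1ccc(C=O)cc1 | intermediate
14 | (2E)-3-[4-(methoxymethoxy)phenyl]prop-2-enal | COCOc1ccc(/C=C/C=O)cc1 | intermediate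
15 | 3-methoxy-5-(methoxymethoxy)-6-(3-methylbut-2-en-1-yl)benzyne (1,2-didehydrobenzene) | COC1=CC(OCOC)=C(CC=C(C)C)C#C1 | intermediate (not isolated)
16 | (±)-3-methoxy-5-(methoxymethoxy)-2-{(E)-2-[4-(methoxymethoxy)phenyl]ethenyl}-6-(3-methylbut-2-en-1-yl)-2H-benzo[b]oxete (racemic, stereocentre left unspecified) | COCOc1ccc(/C=C/C2Oc3c(CC=C(C)C)c(OCOC)cc(OC)c32)cc1 | intermediate (not isolated)
17 | (6Z)-5-methoxy-3-(methoxymethoxy)-6-{(2E)-3-[4-(methoxymethoxy)phenyl]prop-2-en-1-ylidene}-2-(3-methylbut-2-en-1-yl)cyclohexa-2,4-dien-1-one | O=C1/C(=C\C=C\c2ccc(OCOC)cc2)C(OC)=CC(OCOC)=C1CC=C(C)C | intermediate (not isolated)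
18 | (±)-5-methoxy-7-(methoxymethoxy)-2-[4-(methoxymethoxy)phenyl]-8-(3-methylbut-2-en-1-yl)-2H-chromene (racemic, stereocentre left unspecified) | COc1cc(OCOC)c(CC=C(C)C)c2c1C=CC(c1ccc(OCOC)cc1)O2 | intermediate
19 | (2S,3S)-5-methoxy-7-(methoxymethoxy)-2-[4-(methoxymethoxy)phenyl]-8-(3-methylbut-2-en-1-yl)-3-(4,4,5,5-tetramethyl-1,3,2-dioxaborolan-2-yl)chromane (2,3-trans) | COc1cc(OCOC)c(CC=C(C)C)c2c1C[C@H](B1OC(C)(C)C(C)(C)O1)[C@@H](c1ccc(OCOC)cc1)O2 | intermediate (not isolated)
20 | (2R,3S)-5-methoxy-7-(methoxymethoxy)-2-[4-(methoxymethoxy)phenyl]-8-(3-methylbut-2-en-1-yl)chroman-3-ol | COc1cc(OCOC)c(CC=C(C)C)c2c1C[C@H](O)[C@@H](c1ccc(OCOC)cc1)O2 | intermediate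
21 | 8-prenylafzelechin 5-methyl ether, (2R,3S)-2-(4-hydroxyphenyl)-5-methoxy-8-(3-methylbut-2-en-1-yl)chromane-3,7-diol | COc1cc(O)c(CC=C(C)C)c2c1C[C@H](O)[C@@H](c1ccc(O)cc1)O2 | target

Total step count: 11
Longest linear sequence: 9 steps (steps 1 to 6, then 9, 10 and 11)

Steps most likely to fail

Step 9. The carbonyl oxygen may add to the aryne with the wrong orientation (at C4a instead of C8a), or the o-quinone methide may be captured by a second aryne before it cyclizes. The fallback replaces aryne capture by a phenol–enal condensation and sets out from 4. Partial acidic methanolysis (HCl cat., MeOH, 0 °C, stopped early, 4 recycled) removes one of the two equivalent acetals and gives 5-methoxy-3-(methoxymethoxy)-2-(3-methylbut-2-en-1-yl)phenol F1, in which C4a is the only free position ortho to the hydroxyl. Heating this phenol with enal 14 and ethylenediamine diacetate (cat.) in toluene should give, by ortho C-alkylation and loss of water, the same o-quinone methide 17, which closes to 18. The fallback comes back to the route at 18.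

Step 10. The chiral copper boryl may discriminate poorly between the two enantiomers of 18, or borylcupration of the electron-rich styrene flanked by the C5 methoxy group may be sluggish. The fallback uses a diastereoselective but non-enantioselective hydroboration followed by physical resolution and sets out from 18. CuCl with 4,5-bis(diphenylphosphino)-9,9-dimethylxanthene, B2pin2 (1.1 equiv), NaOtBu and MeOH in THF should give the racemic 2,3-trans pinacol boronate F2. Oxidation (H2O2, NaOH) gives the racemic 2,3-trans alcohol F3. Preparative chromatography on a chiral stationary phase (amylose tris(3,5-dimethylphenylcarbamate)) then separates 20 from its (2S,3R)-enantiomer F4. The fallback comes back to the route at 20.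

Step 11. Acid may promote cyclization of the prenyl group onto the freed C7 phenol (chroman formation) or ionization of the C2–O1 bond with epimerization at C2, in competition with acetal cleavage. The fallback replaces Brønsted-acid solvolysis by silyl exchange under buffered aprotic conditions followed by basic desilylation, and sets out from 20. TMSOTf with 2,2'-bipyridyl in CH2Cl2 at 0 °C should exchange both aryl acetals for trimethylsilyl ethers and silylate the C3 hydroxyl, giving (2R,3S)-5-methoxy-8-(3-methylbut-2-en-1-yl)-3,7-bis(trimethylsilyloxy)-2-[4-(trimethylsilyloxy)phenyl]chromane F5. K2CO3 in MeOH at 0 °C then removes the three silyl groups. The fallback comes back to the route at 21.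

Further compounds
F1 | step 9 | 5-methoxy-3-(methoxymethoxy)-2-(3-methylbut-2-en-1-yl)phenol | COCOc1cc(OC)cc(O)c1CC=C(C)C
F2 | step 10 | racemic 2,3-trans-5-methoxy-7-(methoxymethoxy)-2-[4-(methoxymethoxy)phenyl]-8-(3-methylbut-2-en-1-yl)-3-(4,4,5,5-tetramethyl-1,3,2-dioxaborolan-2-yl)chromane (both enantiomers written) | COc1cc(OCOC)c(CC=C(C)C)c2c1C[C@H](B1OC(C)(C)C(C)(C)O1)[C@@H](c1ccc(OCOC)cc1)O2.COc1cc(OCOC)c(CC=C(C)C)c2c1C[C@@H](B1OC(C)(C)C(C)(C)O1)[C@H](c1ccc(OCOC)cc1)O2
F3 | step 10 | racemic 2,3-trans-5-methoxy-7-(methoxymethoxy)-2-[4-(methoxymethoxy)phenyl]-8-(3-methylbut-2-en-1-yl)chroman-3-ol (both enantiomers written) | COc1cc(OCOC)c(CC=C(C)C)c2c1C[C@H](O)[C@@H](c1ccc(OCOC)cc1)O2.COc1cc(OCOC)c(CC=C(C)C)c2c1C[C@@H](O)[C@H](c1ccc(OCOC)cc1)O2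
F4 | step 10 | (2S,3R)-5-methoxy-7-(methoxymethoxy)-2-[4-(methoxymethoxy)phenyl]-8-(3-methylbut-2-en-1-yl)chroman-3-ol | COc1cc(OCOC)c(CC=C(C)C)c2c1C[C@@H](O)[C@H](c1ccc(OCOC)cc1)O2
F5 | step 11 | (2R,3S)-5-methoxy-8-(3-methylbut-2-en-1-yl)-3,7-bis(trimethylsilyloxy)-2-[4-(trimethylsilyloxy)phenyl]chromane | COc1cc(O[Si](C)(C)C)c(CC=C(C)C)c2c1C[C@H](O[Si](C)(C)C)[C@@H](c1ccc(O[Si](C)(C)C)cc1)O2
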